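## The problem

The target 41, the seventeenth member of the gibberellin A series, is a trans-fused hydrindane (rings A and B) that carries a bicyclo[3.2.1]octane (rings C and D) across C8–C9. Seven stereocentres (C4, C5, C6, C8, C9, C10, C13) lie on these rings, and three of them (C4, C8, C10) are quaternary carbons. C4 and C10 hold the carboxyl carbons C19 and C20 in a 1,3-diaxial relation on the α face of ring A, so the second cannot be brought in by an external reagent once the first is in place, and their oxygens close to a δ-lactone at any mixed oxidation level. The third carboxyl (C7) sits on C6 next to quaternary C8, cis to C15, and is epimerisable as soon as it is an aldehyde or ester. The C13 bridgehead alcohol with the C16 methylene does not tolerate strong acid, its 16-nor-ketone undergoes an α-ketol shift when the hydroxyl is free, and the methylene survives neither allylic oxidation nor hydrogenation. Stereochemical information can be relayed: C6 sets a C10 carbinol (1,3-cis reduction), a C10–O bond sets C8 by a suprafacial shift, C8 fixes C9 (cis-hydrindanone) and C13 (bridge), and a C1 carbinol sets C5 and C4. The feature that invites the key step is that C19, C4, C3, C2 and C1 are the chain of an α-methyl δ-lactone whose ring oxygen sits on C1, allylic to a C10=C5 double bond of ring B, so that a [3,3] shift of its silyl ketene acetal forms C4–C5, closes ring A and frees the C19 acid.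

## Retrosynthesis

**Carboxyl groups and methylene (41 back to 37).** No skeletal bond is cut. The three acids of 41 are taken back through silyl ether 40 and trialdehyde 39 to triol 38, and the methylene of 38 to nor-ketone 37. Oxidising C7, C19 and C20 together from the alcohol level avoids the 19,20-lactone, which would form if the two neighbours were at different oxidation levels. The Wittig reaction comes before the aldehydes exist, and the 13-oxygen stays silylated until the last step so that no free α-ketol meets acid or base. The forward steps must oxidise a 1,5-diol without lactol formation and spare the alkene.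

**C10–C20 (36, 35 back to 32, then to 28).** The angular carbon is cut from C10. An external nucleophile adding to a 1(10)-en-2-one would come from the β face, away from the axial C19 group, which is the wrong face. Delivery from an oxygen on the α face of C2 by a [2,3] shift (33 to 35) puts C20 syn to C19 by necessity. The 2α-alcohol 32 comes from enone 31, and 31 from allylic oxidation of the 1(10)-ene 30. C19 is held at the alcohol level (29, 30) because a C19 ester would capture the 2α-alkoxide as a γ-lactone. The precursor is the 1(10)-ene acid 28, which lacks one quaternary centre and one stereocentre.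

**C4–C5, ring A (28 back to 25).** This is the key cut. The C4–C5 bond is broken and the C1–O bond re-formed, which turns the cyclohexene acid 28 into the δ-lactone 25 on the ring B cyclopentene. Against an intermolecular alkylation at C4 or an intramolecular Diels–Alder closure of ring A, this cut makes the quaternary C4 and the C5 stereocentre in one intramolecular event whose face is dictated by one carbinol centre. The precursor has one ring and two stereocentres less; C4 of the lactone need not be controlled. The forward reaction must enolise the lactone cleanly and pass through a boat transition state.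

**C1–C10 and C1–C2 (25 back to 20 and 21).** Lactone 25 is opened to hydroxy ester 24 and taken to enone 23, which is cut on both sides of the C1 carbonyl: enol triflate 20, carbon monoxide and the alkylborane 22 from ester 21. An aldehyde plus organometallic route would give both C1 epimers and need an oxidation before the reduction. The ketone allows reagent-controlled reduction, which is what the key step depends on.

**C13–C16, ring D (20 back to 17).** Ring D is cut between the carbinol and the ketone of α-ketol 18, giving keto aldehyde 17. A benzoin-type closure gives the 13-hydroxy-16-ketone at once. An alkyne–ketone reductive closure would give the methylene too early and would cost an ozonolysis. The enol triflate in ring B keeps C10 from competing as a second ketone. Ketal and silyl ether (19, 20) are then needed for the later steps.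

**C8–C15 (17, 15, 14 back to 9).** The two-carbon arm is cut from quaternary C8 by a Claisen retron: ester 11 comes from allylic alcohol 9. A conjugate addition to a ring-fusion enone would leave the face at C8 to the small difference between two methylene groups. The suprafacial shift instead places C15 cis to C7 because the C10 oxygen is cis to C7. The C10 oxygen lost in the shift is restored by hydroboration and oxidation (13, 14) and then masked as the enol triflate 15. C9 is set by equilibration of 14.

**Dearomatisation (9 back to 7).** The ring C ketal and the C8=C9 alkene of 9 are the Birch pattern of a 3,4-dialkylanisole (8 from 7). All nine carbons of rings B and C, with oxygen at C10 and C13, are therefore those of a 5-methoxyindan-1-ol. The reduction must spare the benzylic C–O bond.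

**C9–C10 and C6–C8 (7 back to 1 and 2).** Indanol 7 comes from diol 6 and keto acid 5, which is cut at the aryl–acyl bond (Friedel–Crafts) to the arylsuccinate 3. The aryl–C6 bond of 3 is made by asymmetric conjugate addition of boronic acid 1 to fumarate 2. This puts the only catalyst-set ring stereocentre (C6) at the start, where it is cheap, and every later ring stereocentre except C1 is derived from it.

## Roads not taken

**Alternative 1:** The cut goes through C8–C9 and C11–C12. A ring A cyclohexane A1 carries C4, C5, C6 and C10 with all three esters, a vinyl group on C10 and, on C6, a 2-silyloxydiene with the propargyl arm. It would close rings B and C in one intramolecular Diels–Alder reaction to the tricyclic silyl enol ether A2.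
- Merits: two rings, two C–C bonds, C8 and C9 in one step; the C13 silyl enol ether is placed to close ring D onto the alkyne, so 13-oxygen and 16-methylene arrive late and unprotected; the carboxyls are at their final level throughout.
- Weak points: A1 already contains the two quaternary carbons C4 and C10 flanking C5, plus C5 and C6, on a monocycle, where none of the relay effects of the polycycle is available. The dienophile is an unactivated vinyl group on a quaternary carbon facing an electron-rich diene, so high temperature is needed. The three-atom tether leaves the B/C fusion and the configuration at C8 to the conformation of a flexible chain.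
- Comparison: this road is better in convergence and in oxidation-state economy. The chosen plan is longer and pays with a reduction–oxidation detour at C19. Against this it sets that each stereocentre is fixed by a tether, a suprafacial shift or a reagent.

**Alternative 2:** The cut is the C6–C8 bond, read backwards as the C7–C8 bond of a six-membered ring B. The 6-mesylate 7-ol A3 of an ent-kauranoid would contract under base: C8 migrates from C7 to C6 as mesylate leaves, giving the 7-aldehyde A4.
- Merits: the step is stereospecific (inversion at C6, retention at C8), delivers C7 one oxidation from the acid, and rings C and D with the methylene are already present.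
- Weak points: the whole problem moves into A3. It needs a kaurane skeleton with C19 and C20 both oxidised, the 13-oxygen, and a stereodefined, selectively mesylated 6,7-diol between C5 and quaternary C8. Hydride shift to the 6-ketone and epoxide closure are the usual competitors, and the methylene must survive the diol chemistry.
- Comparison: with a natural kauranoid of the right oxidation pattern this would be much the shortest road, an advantage the chosen plan cannot match. From simple materials it demands a complete tetracyclic synthesis before its key step, whereas the chosen plan reaches its key step from a substituted indane.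

**Alternative 3:** The cut is C12–C13. In the hydrindane triester A5, C8 is the spiro carbon of a cyclopentane-1,2-dione and C9 bears an acetyl group. Its enamine adds to one of the two carbonyls to give the 13-hydroxy-11,16-dione A6.
- Merits: ring C, the bridgehead alcohol and the 16-ketone arise in one step at the right oxidation levels with no protecting group, and A6 is a direct olefination substrate.
- Weak points: A5 again needs the ring A stereotetrad first, now next to a very congested C8–C9 pair. The choice between the two diastereotopic carbonyls decides C8 and C13 together and rests only on the reach of the C9 side chain. The free α-ketol forms under amine catalysis, where retro-aldol and ketol shift are open. The C11 ketone must then be removed beside a C9 that is epimerisable as long as the ketone is there.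
- Comparison: this road is more economical at rings C and D, where the chosen plan spends five steps on closure and protection. The chosen plan sets against this that C8, C9 and C13 are fixed early on a simple bicycle and that its α-ketol is never exposed unprotected.

Key step: step 18

Remark 1: Locants C1–C20 and the face descriptors α (face of C19 and C20) and β (face of H5, H9, C7 and C15) follow gibberellane usage and are kept for the corresponding atoms of all intermediates.
Remark 2: The antipode of the chiral diene ligand in step 1 is taken to be the one whose enantioface preference gives the (S)-succinate 3.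
Remark 3: Ester 21 is taken as a purchased reagent; C4 in 23–26 and C9/C10 in 12 and 13 are written without configuration because both epimers are carried on and converge.

## Steps

Step 1
Reactants: 1 (3-methoxyphenyl)boronic acid; 2 di-tert-butyl fumarate
Product: 3 di-tert-butyl (S)-2-(3-methoxyphenyl)succinate
Conditions: [RhCl(C2H4)2]2 (2.5 mol %), chiral 2,5-dibenzylbicyclo[2.2.1]hepta-2,5-diene (5.5 mol %), KOH (10 mol %), dioxane/H2O, 50 °C
Reagents that add atoms: none
Why: Rhodium-catalysed asymmetric 1,4-addition of an arylboronic acid to a fumarate (Hayashi–Miyaura reaction) with a chiral diene ligand is an established route to 2-arylsuccinates; aryl transfer to one enantioface of the symmetric diester sets C6.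

Step 2
Reactants: 3 di-tert-butyl (S)-2-(3-methoxyphenyl)succinate
Product: 5 (S)-6-methoxy-3-oxo-2,3-dihydro-1H-indene-1-carboxylic acid, via diacid 4 (not isolated)
Conditions: CF3CO2H, CH2Cl2, rt; concentrate; P2O5 in MeSO3H (1:10 w/w), 50 °C
Reagents that add atoms: none
Why: Acidolysis of the tert-butyl esters is followed by intramolecular Friedel–Crafts acylation; only the CH2CO2H arm can reach an ortho carbon in a five-membered closure, and it attacks para to the methoxy group. The stereocentre is α only to a free carboxyl and should not enolise under these conditions.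

Step 3
Reactants: 5 (S)-6-methoxy-3-oxo-2,3-dihydro-1H-indene-1-carboxylic acid
Product: 6 (1R,3S)-3-(hydroxymethyl)-5-methoxy-2,3-dihydro-1H-inden-1-ol
Conditions: LiAlH4 (3 equiv), THF, 0 °C to reflux; aqueous NaOH work-up
Reagents that add atoms: none
Why: Hydride reduction of carboxylate and ketone; hydride should add to C10 anti to the aluminium carboxylate on C6, giving the 1,3-cis diol (C10–OH and C7 both β). Any trans isomer would be removed by crystallisation.

Step 4
Reactants: 6 (1R,3S)-3-(hydroxymethyl)-5-methoxy-2,3-dihydro-1H-inden-1-ol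
Product: 7 (1R,3S)-3-[(tert-butyldimethylsilyloxy)methyl]-5-methoxy-2,3-dihydro-1H-inden-1-ol
Conditions: TBSCl (1.05 equiv), imidazole, CH2Cl2, −20 to 0 °C
Reagents that add atoms: tert-butyldimethylsilyl chloride CC(C)(C)[Si](C)(C)Cl
Why: Silylation distinguishes the primary alcohol from the secondary benzylic one on steric grounds.

Step 5
Reactants: 7 (1R,3S)-3-[(tert-butyldimethylsilyloxy)methyl]-5-methoxy-2,3-dihydro-1H-inden-1-ol
Product: 8 (1R,3S)-3-[(tert-butyldimethylsilyloxy)methyl]-5-methoxy-2,3,4,7-tetrahydro-1H-inden-1-ol
Conditions: Li (8 equiv), NH3(l)/THF, t-BuOH (4 equiv), −78 to −33 °C; isoprene, then MeOH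
Reagents that add atoms: none
Why: Birch reduction of a 3,4-dialkylanisole protonates C14 and C11 and leaves the enol ether C12=C13 and the tetrasubstituted C8=C9. The benzylic C10–O bond is present as its lithium alkoxide, a poor leaving group for hydrogenolysis, and excess metal is destroyed before any acidic quench.

Step 6
Reactants: 8 (1R,3S)-3-[(tert-butyldimethylsilyloxy)methyl]-5-methoxy-2,3,4,7-tetrahydro-1H-inden-1-ol
Product: 9 (1R,3S)-3-[(tert-butyldimethylsilyloxy)methyl]-5,5-(ethylenedioxy)-2,3,4,5,6,7-hexahydro-1H-inden-1-ol
Conditions: ethylene glycol (5 equiv), pyridinium p-toluenesulfonate (5 mol %), CH2Cl2, rt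
Reagents that add atoms: ethylene glycol OCCO
Why: Acid-catalysed addition of the diol to the enol ether (protonation at C12) gives the C13 ketal directly; C8=C9 stays in place because only the free ketone could draw it into conjugation.

Step 7
Reactants: 9 (1R,3S)-3-[(tert-butyldimethylsilyloxy)methyl]-5,5-(ethylenedioxy)-2,3,4,5,6,7-hexahydro-1H-inden-1-ol
Product: 11 bicyclic 9(10)-ene ethyl ester (C8 quaternary with β-CH2CO2Et; 6β-CH2OTBS; C13 ketal), via ketene acetal 10 (not isolated)
Conditions: MeC(OEt)3 (10 equiv), EtCO2H (10 mol %), 140 °C, EtOH distilled off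
Reagents that add atoms: triethyl orthoacetate CCOC(C)(OCC)OCC
Why: Johnson–Claisen rearrangement: the ketene acetal on the β C10 oxygen transfers its CH2CO2Et carbon suprafacially to C8, so C15 arrives on the β face, cis to C7, and the quaternary centre is set by chirality transfer. The double bond moves to C9=C10.

Step 8
Reactants: 11 bicyclic 9(10)-ene ethyl ester
Product: 13 C10 alcohol (isomer mixture at C9 and C10), via alkylborane 12 (not isolated)
Conditions: BH3·THF (1.5 equiv), THF, 0 °C to rt; then H2O2 (30 %), aqueous NaOH, 0 °C
Reagents that add atoms: hydrogen peroxide OO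
Why: Hydroboration–oxidation places boron, then oxygen, on the less substituted C10; the hindered neopentyl-type ester survives the short cold treatment. The configurations formed at C9 and C10 are corrected or removed in step 9.

Step 9
Reactants: 13 C10 alcohol
Product: 14 cis-hydrindanone (C10 ketone; 9β-H; C8 β-CH2CO2Et; 6β-CH2OTBS; C13 ketal)
Conditions: Dess–Martin periodinane, NaHCO3, CH2Cl2, rt; then DBU (0.2 equiv), CH2Cl2, rt
Reagents that add atoms: none
Why: Oxidation gives the ketone, and base equilibration at C9 gives the cis-fused 1-hydrindanone (H9 cis to the C8 arm), the stable fusion for such ketones with an angular substituent (compare 15-oxo steroids with 14β-H).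

Step 10
Reactants: 14 cis-hydrindanone
Product: 15 bicyclic enol triflate (C10–OTf; C10=C5; ethyl ester; C13 ketal)
Conditions: KN(SiMe3)2 (1.05 equiv), THF, −78 °C; PhNTf2, −78 to 0 °C
Reagents that add atoms: N-phenylbis(trifluoromethanesulfonimide) O=S(=O)(N(c1ccccc1)S(=O)(=O)C(F)(F)F)C(F)(F)F
Why: Kinetic deprotonation takes the C5 methylene rather than the hindered C9 methine or the less acidic ester, and O-triflation gives the C10=C5 enol triflate. This also masks C10 while ring D is built.

Step 11
Reactants: 15 bicyclic enol triflate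
Product: 16 aldehyde (C16 CHO; C13 ketal; enol triflate)
Conditions: i-Bu2AlH (1.1 equiv), CH2Cl2, −78 °C; aqueous KNaC4H4O6
Reagents that add atoms: none
Why: Partial reduction of the ester through the stable tetrahedral aluminate gives the aldehyde; enol triflates, ketals and silyl ethers are inert.

Step 12
Reactants: 16 aldehyde
Product: 17 keto aldehyde (C13 ketone; C16 CHO; enol triflate)
Conditions: pyridinium p-toluenesulfonate (0.3 equiv), acetone/H2O (9:1), 50 °C
Reagents that add atoms: water O
Why: Mild hydrolysis of an unhindered cyclohexanone ketal; the primary silyl ether and the enol triflate tolerate this weak acid in a non-alcoholic medium.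

Step 13
Reactants: 17 keto aldehyde
Product: 18 tricyclic α-ketol (13-hydroxy-16-oxo; rings B, C and D; enol triflate; 6β-CH2OTBS)
Conditions: 2-(pentafluorophenyl)-6,7-dihydro-5H-pyrrolo[2,1-c][1,2,4]triazol-2-ium tetrafluoroborate (10 mol %), Et3N (10 mol %), CH2Cl2, rt to 40 °C
Reagents that add atoms: none
Why: N-heterocyclic-carbene-catalysed intramolecular crossed benzoin reaction: the Breslow intermediate of the C16 aldehyde adds to the C13 ketone (5-exo-trig) and closes ring D as the bridged α-ketol. The C15 arm is β on C8, so only one configuration at C13 can form.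

Step 14
Reactants: 18 tricyclic α-ketol
Product: 19 13-O-TBS 16-ketone
Conditions: TBSOTf (1.5 equiv), 2,6-lutidine (3 equiv), CH2Cl2, −78 to 0 °C
Reagents that add atoms: tert-butyldimethylsilyl triflate CC(C)(C)[Si](C)(C)OS(=O)(=O)C(F)(F)F
Why: Silylation of the tertiary bridgehead alcohol with the silyl triflate; the ether blocks the α-ketol shift for the rest of the route and is robust to the later acid step.

Step 15
Reactants: 19 13-O-TBS 16-ketone
Product: 20 tricyclic enol triflate (C16 ethylene ketal; 13-OTBS; 6β-CH2OTBS)
Conditions: Me3SiOCH2CH2OSiMe3 (3 equiv), Me3SiOTf (10 mol %), CH2Cl2, −78 to −20 °C; pyridine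
Reagents that add atoms: 1,2-bis(trimethylsilyloxy)ethane C[Si](C)(C)OCCO[Si](C)(C)C
Why: Ketalisation with the bis-silyl ether under silyl triflate catalysis is aprotic and works for hindered, α-oxygenated cyclopentanone-type ketones; silyl ethers and the enol triflate are unaffected.

Step 16
Reactants: 20 tricyclic enol triflate; 21 methyl 2-methylbut-3-enoate
Product: 23 enone keto ester (C1 ketone on C10; C19 methyl ester; C4 epimers), via B-alkyl borane 22 (not isolated)
Conditions: 21, 9-borabicyclo[3.3.1]nonane, THF, rt; then 20, PdCl2(dppf) (5 mol %), K3PO4 (aq), CO (1 atm), THF/DMF, 50 °C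
Reagents that add atoms: carbon monoxide [C-]#[O+]
Why: 9-BBN hydroborates the terminal alkene of 21 at C2; carbonylative Suzuki–Miyaura coupling (oxidative addition of the enol triflate, CO insertion, B-alkyl transmetalation, reductive elimination) then gives the enone with C1 as the new carbonyl carbon.

Step 17
Reactants: 23 enone keto ester
Product: 25 (1S)-δ-lactone on C10 of the ring B cyclopentene (α-methyl; C4 epimers), via hydroxy ester 24 (not isolated)
Conditions: (R)-tetrahydro-1-methyl-3,3-diphenyl-1H,3H-pyrrolo[1,2-c][1,3,2]oxazaborole (0.2 equiv), BH3·SMe2, THF, −30 °C; MeOH; then pyridinium p-toluenesulfonate (cat.), toluene, 50 °C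
Reagents that add atoms: none
Why: Corey–Bakshi–Shibata reduction: the α-substituted alkenyl group acts as the large substituent and the CH2 chain as the small one, so the (R)-oxazaborolidine should give the (1S)-carbinol under catalyst control, 1,2-selectively. The δ-hydroxy ester then lactonises under mild acid.

Step 18
Reactants: 25 (1S)-δ-lactone
Product: 28 tetracyclic 1(10)-ene 19-acid (C16 ketal; 13-OTBS; 7-OTBS), via silyl ketene acetal 26 (not isolated), via trimethylsilyl ester 27 (not isolated)
Conditions: LiN(i-Pr)2 (1.3 equiv), Me3SiCl/Et3N (3 equiv), THF, −78 °C to rt; toluene, 105 °C; then aqueous citric acid, THF, 0 °C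
Reagents that add atoms: none
Why: LiN(i-Pr)2 with Me3SiCl present gives the endocyclic O-silyl ketene acetal 26 (C4=C19), in which C4 has lost its configuration; on heating C4 bonds to C5 while the C1–O bond breaks in a concerted [3,3]-sigmatropic (Ireland–Claisen) shift to silyl ester 27, hydrolysed to acid 28. The closest known reaction type is the lactone-enolate Claisen rearrangement of 6-alkenyl δ-lactones to cyclohexenecarboxylic acids. Ring A (six-membered, carbocyclic) is closed by the sigmatropic bond formation itself and not by a polar cyclisation: because C2–C3 ties C1 to C4, the array C5=C10–C1–O–C19=C4 can only fold as a boat, a bicyclo[2.2.2]octane-like transition state that converts the lactone atom for atom into the cyclohexene. C5 is controlled by C1: the shift is suprafacial on the allyl unit, so the (1S) carbinol centre from step 17 forces bonding on the α face of C5, anti to the 6β-CH2OTBS arm. C4 is controlled by the ring-fixed ketene acetal geometry (C3 cis to the ring oxygen) within the enforced boat, which places C19 α and the methyl group β whichever C4 epimer of 25 is used. The selectivity the step needs is therefore face selection at C5, and the tether and C1 secure it, since no chair or intermolecular pathway is open. What must be overcome is the contact between the C19 silyloxy group and the C11 methylene under the boat, which is why the smallest silyl group and a non-polar solvent near 105 °C are chosen.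

Step 19
Reactants: 28 tetracyclic 1(10)-ene 19-acid
Product: 29 19-alcohol (1(10)-ene)
Conditions: LiAlH4 (3 equiv), THF, 0 °C to rt; aqueous NaOH work-up
Reagents that add atoms: none
Why: Hydride reduction of the hindered acid to the neopentyl alcohol; with C19 at the alcohol level, neither the 2α-alkoxide of step 23 nor the C20 alkoxide of step 24 can be trapped as a lactone.

Step 20
Reactants: 29 19-alcohol
Product: 30 19-O-TBS ether (1(10)-ene)
Conditions: TBSOTf (1.3 equiv), 2,6-lutidine, CH2Cl2, −78 °C
Reagents that add atoms: tert-butyldimethylsilyl triflate CC(C)(C)[Si](C)(C)OS(=O)(=O)C(F)(F)F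
Why: Silylation of the only free hydroxyl; the group matches the one on C7 so that both leave together in step 26.

Step 21
Reactants: 30 19-O-TBS ether
Product: 31 1(10)-en-2-one
Conditions: CrO3 (15 equiv), 3,5-dimethylpyrazole (15 equiv), CH2Cl2, −20 °C
Reagents that add atoms: chromium trioxide O=[Cr](=O)=O
Why: Allylic oxidation with the CrO3–3,5-dimethylpyrazole complex converts the methylene next to the CH end of a trisubstituted ring alkene into the enone (as C7 in 5-ene steroids). Here that position is C2; the other allylic positions, C5 and C9, are methines and cannot become ketones.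

Step 22
Reactants: 31 1(10)-en-2-one
Product: 32 2α-ol (1(10)-ene; 19-OTBS)
Conditions: i-Bu2AlH (1.5 equiv), toluene, −78 °C; aqueous KNaC4H4O6
Reagents that add atoms: none
Why: 1,2-Reduction of the enone by a bulky hydride; approach to C2 from the β face avoids the axial 4α-CH2OTBS group in the 1,3-position and gives the axial 2α-alcohol.

Step 23
Reactants: 32 2α-ol
Product: 33 2α-(tributylstannylmethyl) ether
Conditions: KH (2 equiv), Bu3SnCH2I (1.5 equiv), 18-crown-6 (cat.), THF, 0 °C to rt
Reagents that add atoms: (iodomethyl)tributylstannane CCCC[Sn](CCCC)(CCCC)CI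
Why: Williamson etherification of the potassium alkoxide with the reactive iodomethylstannane; no other acidic or electrophilic site is present.

Step 24
Reactants: 33 2α-(tributylstannylmethyl) ether
Product: 35 20-hydroxy-1-ene (C10 quaternary; C20 α), via lithiomethyl ether 34 (not isolated)
Conditions: n-BuLi (2.5 equiv), THF, −78 °C; aqueous NH4Cl at −78 °C
Reagents that add atoms: none
Why: Still–Wittig [2,3]-sigmatropic rearrangement: tin–lithium exchange gives the α-alkoxymethyllithium, which shifts suprafacially from the axial 2α oxygen to the α face of C10. This forms C10–C20 and the quaternary centre syn to C19 and moves the double bond to C1=C2.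

Step 25
Reactants: 35 20-hydroxy-1-ene
Product: 36 20-alcohol with saturated ring A (C16 ketal; 13-OTBS; 7,19-bis-OTBS)
Conditions: H2 (1 atm), Pd/C (10 %), EtOAc, rt
Reagents that add atoms: none
Why: Catalytic hydrogenation of the cis-disubstituted alkene; no stereocentre is formed and ketal and silyl ethers are stable.

Step 26
Reactants: 36 20-alcohol with saturated ring A
Product: 37 7,19,20-triol 16-ketone (13-OTBS)
Conditions: HCl (2 M aq), THF, rt to 40 °C
Reagents that add atoms: water O
Why: Aqueous acid cleaves the two primary silyl ethers and then the ketal; the tertiary bridgehead silyl ether hydrolyses far more slowly and cannot ionise, so it should stay and no free α-ketol is exposed.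

Step 27
Reactants: 37 7,19,20-triol 16-ketone
Product: 38 7,19,20-triol 16-methylene (13-OTBS)
Conditions: Ph3PCH3Br (8 equiv), KOt-Bu (7.5 equiv), THF, rt to 60 °C
Reagents that add atoms: methyltriphenylphosphonium bromide C[P+](c1ccccc1)(c1ccccc1)c1ccccc1.[Br-]
Why: Wittig methylenation of the nor-ketone with excess ylide; the hydroxyls are tolerated as alkoxides, and the 13-silyl ether rules out the base-induced α-ketol shift.

Step 28
Reactants: 38 7,19,20-triol 16-methylene
Product: 39 7,19,20-trial (13-OTBS)
Conditions: (COCl)2 (6 equiv), DMSO (12 equiv), CH2Cl2, −78 °C; Et3N (20 equiv), −78 to −20 °C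
Reagents that add atoms: none
Why: Swern oxidation: all three hydroxyls become alkoxysulfonium ions before base is added, so no hydroxy aldehyde is present that could close to a 19,20-lactol and stop at the lactone. The cold work-up limits epimerisation at C6, where the natural 6β arrangement is expected to be the more stable one.

Step 29
Reactants: 39 7,19,20-trial
Product: 40 13-O-TBS ether of the target gibberellin (7,19,20-triacid; 16-methylene)
Conditions: NaClO2, NaH2PO4, 2-methylbut-2-ene, t-BuOH/H2O, 0 °C to rt
Reagents that add atoms: sodium chlorite [Na+].[O-]Cl=O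
Why: Pinnick oxidation of the three aldehydes; the scavenger removes hypochlorous acid and so protects the C16 methylene, and the buffered medium leaves the silyl ether and C6 untouched.

Step 30
Reactants: 40 13-O-TBS ether of the target gibberellin
Product: 41 target gibberellin (13-hydroxy-16-methylene 7,19,20-triacid; seventeenth gibberellin of the A series)
Conditions: HF·pyridine, THF, 0 °C to rt
Reagents that add atoms: none
Why: Fluoride-driven cleavage of the tertiary silyl ether under weakly acidic conditions; the bridgehead carbon cannot ionise, so the allylic alcohol and the methylene should not rearrange.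

## Compound list

1 | (3-methoxyphenyl)boronic acid | OB(O)c1cccc(OC)c1 | starting material
2 | di-tert-butyl fumarate | CC(C)(C)OC(=O)/C=C/C(=O)OC(C)(C)C | starting material
3 | di-tert-butyl (S)-2-(3-methoxyphenyl)succinate | CC(C)(C)OC(=O)C[C@@H](c1cccc(OC)c1)C(=O)OC(C)(C)C | intermediate
4 | (S)-2-(3-methoxyphenyl)succinic acid (diacid, not isolated) | OC(=O)C[C@@H](c1cccc(OC)c1)C(=O)O | intermediate
5 | (S)-6-methoxy-3-oxo-2,3-dihydro-1H-indene-1-carboxylic acid | O=C1C[C@H](C(=O)O)c2cc(OC)ccc21 | intermediate
6 | (1R,3S)-3-(hydroxymethyl)-5-methoxy-2,3-dihydro-1H-inden-1-ol (cis) | O[C@@H]1C[C@H](CO)c2cc(OC)ccc21 | intermediate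
7 | (1R,3S)-3-[(tert-butyldimethylsilyloxy)methyl]-5-methoxy-2,3-dihydro-1H-inden-1-ol | O[C@@H]1C[C@H](CO[Si](C)(C)C(C)(C)C)c2cc(OC)ccc21 | intermediate
8 | (1R,3S)-3-[(tert-butyldimethylsilyloxy)methyl]-5-methoxy-2,3,4,7-tetrahydro-1H-inden-1-ol | O[C@@H]1C[C@H](CO[Si](C)(C)C(C)(C)C)C2=C1CC=C(OC)C2 | intermediate
9 | (1R,3S)-3-[(tert-butyldimethylsilyloxy)methyl]-5,5-(ethylenedioxy)-2,3,4,5,6,7-hexahydro-1H-inden-1-ol | O[C@@H]1C[C@H](CO[Si](C)(C)C(C)(C)C)C2=C1CCC3(OCCO3)C2 | intermediate
10 | 1-ethoxyvinyl ether of 9 (ketene acetal, not isolated) | C=C(OCC)O[C@@H]1C[C@H](CO[Si](C)(C)C(C)(C)C)C2=C1CCC3(OCCO3)C2 | intermediate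
11 | bicyclic 9(10)-ene ethyl ester: C8 quaternary with β-CH2CO2Et, 6β-CH2OTBS, C13 ethylene ketal | CCOC(=O)C[C@]12CC3(OCCO3)CCC1=CC[C@@H]2CO[Si](C)(C)C(C)(C)C | intermediate
12 | C10 alkylborane from 11 (C9/C10 isomers, not isolated) | CCOC(=O)C[C@]12CC3(OCCO3)CCC1C(B)C[C@@H]2CO[Si](C)(C)C(C)(C)C | intermediate
13 | C10 alcohol (C9/C10 isomer mixture) | CCOC(=O)C[C@]12CC3(OCCO3)CCC1C(O)C[C@@H]2CO[Si](C)(C)C(C)(C)C | intermediate
14 | cis-hydrindanone: C10 ketone, 9β-H, C8 β-CH2CO2Et, 6β-CH2OTBS, C13 ketal | CCOC(=O)C[C@]12CC3(OCCO3)CC[C@H]1C(=O)C[C@@H]2CO[Si](C)(C)C(C)(C)C | intermediate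
15 | bicyclic enol triflate: C10–OTf, C10=C5, ethyl ester, C13 ketal | CCOC(=O)C[C@]12CC3(OCCO3)CC[C@H]1C(OS(=O)(=O)C(F)(F)F)=C[C@@H]2CO[Si](C)(C)C(C)(C)C | intermediate
16 | aldehyde: C16 CHO, C13 ketal, enol triflate | O=CC[C@]12CC3(OCCO3)CC[C@H]1C(OS(=O)(=O)C(F)(F)F)=C[C@@H]2CO[Si](C)(C)C(C)(C)C | intermediate
17 | keto aldehyde: C13 ketone, C16 CHO, enol triflate | O=CC[C@]12CC(=O)CC[C@H]1C(OS(=O)(=O)C(F)(F)F)=C[C@@H]2CO[Si](C)(C)C(C)(C)C | intermediate
18 | tricyclic α-ketol: 13-hydroxy-16-oxo, rings B, C and D, enol triflate, 6β-CH2OTBS | O=C1C[C@]23C[C@@]1(O)CC[C@H]2C(OS(=O)(=O)C(F)(F)F)=C[C@@H]3CO[Si](C)(C)C(C)(C)C | intermediate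
19 | 13-O-TBS 16-ketone | O=C1C[C@]23C[C@@]1(O[Si](C)(C)C(C)(C)C)CC[C@H]2C(OS(=O)(=O)C(F)(F)F)=C[C@@H]3CO[Si](C)(C)C(C)(C)C | intermediate
20 | tricyclic enol triflate: C16 ethylene ketal, 13-OTBS, 6β-CH2OTBS | C14(OCCO4)C[C@]23C[C@@]1(O[Si](C)(C)C(C)(C)C)CC[C@H]2C(OS(=O)(=O)C(F)(F)F)=C[C@@H]3CO[Si](C)(C)C(C)(C)C | intermediate
21 | methyl 2-methylbut-3-enoate | C=CC(C)C(=O)OC | starting material
22 | B-(4-methoxy-3-methyl-4-oxobutyl)-9-borabicyclo[3.3.1]nonane (not isolated) | COC(=O)C(C)CCB1C2CCCC1CCC2 | intermediate
23 | enone keto ester: C1 ketone on C10, C19 methyl ester, C4 epimers | C14(OCCO4)C[C@]23C[C@@]1(O[Si](C)(C)C(C)(C)C)CC[C@H]2C(C(=O)CCC(C)C(=O)OC)=C[C@@H]3CO[Si](C)(C)C(C)(C)C | intermediate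
24 | (1S)-hydroxy ester (C4 epimers, not isolated) | C14(OCCO4)C[C@]23C[C@@]1(O[Si](C)(C)C(C)(C)C)CC[C@H]2C([C@@H](O)CCC(C)C(=O)OC)=C[C@@H]3CO[Si](C)(C)C(C)(C)C | intermediate
25 | (1S)-δ-lactone on C10 of the ring B cyclopentene, α-methyl (C4 epimers); key-step precursor | C14(OCCO4)C[C@]23C[C@@]1(O[Si](C)(C)C(C)(C)C)CC[C@H]2C(=C[C@@H]3CO[Si](C)(C)C(C)(C)C)[C@@H]1CCC(C)C(=O)O1 | intermediate
26 | trimethylsilyl ketene acetal of 25 (not isolated) | C14(OCCO4)C[C@]23C[C@@]1(O[Si](C)(C)C(C)(C)C)CC[C@H]2C(=C[C@@H]3CO[Si](C)(C)C(C)(C)C)[C@@H]1CCC(C)=C(O[Si](C)(C)C)O1 | intermediate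
27 | trimethylsilyl ester of 28 (not isolated) | C14(OCCO4)C[C@]23C[C@@]1(O[Si](C)(C)C(C)(C)C)CC[C@H]2C1=CCC[C@@](C)(C(=O)O[Si](C)(C)C)[C@H]1[C@@H]3CO[Si](C)(C)C(C)(C)C | intermediate
28 | tetracyclic 1(10)-ene 19-acid: C16 ketal, 13-OTBS, 7-OTBS; key-step product | C14(OCCO4)C[C@]23C[C@@]1(O[Si](C)(C)C(C)(C)C)CC[C@H]2C1=CCC[C@@](C)(C(=O)O)[C@H]1[C@@H]3CO[Si](C)(C)C(C)(C)C | intermediate
29 | 19-alcohol (1(10)-ene) | C14(OCCO4)C[C@]23C[C@@]1(O[Si](C)(C)C(C)(C)C)CC[C@H]2C1=CCC[C@@](C)(CO)[C@H]1[C@@H]3CO[Si](C)(C)C(C)(C)C | intermediate
30 | 19-O-TBS ether (1(10)-ene) | C14(OCCO4)C[C@]23C[C@@]1(O[Si](C)(C)C(C)(C)C)CC[C@H]2C1=CCC[C@@](C)(CO[Si](C)(C)C(C)(C)C)[C@H]1[C@@H]3CO[Si](C)(C)C(C)(C)C | intermediate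
31 | 1(10)-en-2-one | C14(OCCO4)C[C@]23C[C@@]1(O[Si](C)(C)C(C)(C)C)CC[C@H]2C1=CC(=O)C[C@@](C)(CO[Si](C)(C)C(C)(C)C)[C@H]1[C@@H]3CO[Si](C)(C)C(C)(C)C | intermediate
32 | 2α-ol (1(10)-ene, 19-OTBS) | C14(OCCO4)C[C@]23C[C@@]1(O[Si](C)(C)C(C)(C)C)CC[C@H]2C1=C[C@@H](O)C[C@@](C)(CO[Si](C)(C)C(C)(C)C)[C@H]1[C@@H]3CO[Si](C)(C)C(C)(C)C | intermediate
33 | 2α-(tributylstannylmethyl) ether | C14(OCCO4)C[C@]23C[C@@]1(O[Si](C)(C)C(C)(C)C)CC[C@H]2C1=C[C@@H](OC[Sn](CCCC)(CCCC)CCCC)C[C@@](C)(CO[Si](C)(C)C(C)(C)C)[C@H]1[C@@H]3CO[Si](C)(C)C(C)(C)C | intermediate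
34 | 2α-(lithiomethyl) ether (not isolated) | C14(OCCO4)C[C@]23C[C@@]1(O[Si](C)(C)C(C)(C)C)CC[C@H]2C1=C[C@@H](OC[Li])C[C@@](C)(CO[Si](C)(C)C(C)(C)C)[C@H]1[C@@H]3CO[Si](C)(C)C(C)(C)C | intermediate
35 | 20-hydroxy-1-ene: C10 quaternary, C20 α | C14(OCCO4)C[C@]23C[C@@]1(O[Si](C)(C)C(C)(C)C)CC[C@H]2[C@]1(CO)C=CC[C@@](C)(CO[Si](C)(C)C(C)(C)C)[C@H]1[C@@H]3CO[Si](C)(C)C(C)(C)C | intermediate
36 | 20-alcohol with saturated ring A: C16 ketal, 13-OTBS, 7,19-bis-OTBS | C14(OCCO4)C[C@]23C[C@@]1(O[Si](C)(C)C(C)(C)C)CC[C@H]2[C@]1(CO)CCC[C@@](C)(CO[Si](C)(C)C(C)(C)C)[C@H]1[C@@H]3CO[Si](C)(C)C(C)(C)C | intermediate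
37 | 7,19,20-triol 16-ketone (13-OTBS) | O=C1C[C@]23C[C@@]1(O[Si](C)(C)C(C)(C)C)CC[C@H]2[C@]1(CO)CCC[C@@](C)(CO)[C@H]1[C@@H]3CO | intermediate
38 | 7,19,20-triol 16-methylene (13-OTBS) | C=C1C[C@]23C[C@@]1(O[Si](C)(C)C(C)(C)C)CC[C@H]2[C@]1(CO)CCC[C@@](C)(CO)[C@H]1[C@@H]3CO | intermediate
39 | 7,19,20-trial (13-OTBS) | C=C1C[C@]23C[C@@]1(O[Si](C)(C)C(C)(C)C)CC[C@H]2[C@]1(C=O)CCC[C@@](C)(C=O)[C@H]1[C@@H]3C=O | intermediate
40 | 13-O-TBS ether of the target gibberellin: 7,19,20-triacid, 16-methylene | C=C1C[C@]23C[C@@]1(O[Si](C)(C)C(C)(C)C)CC[C@H]2[C@]1(C(=O)O)CCC[C@@](C)(C(=O)O)[C@H]1[C@@H]3C(=O)O | intermediate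
41 | target gibberellin, seventeenth of the A series: ent-13-hydroxygibberell-16-ene-7,19,20-trioic acid | C=C1C[C@]23C[C@@]1(O)CC[C@H]2[C@]1(C(=O)O)CCC[C@@](C)(C(=O)O)[C@H]1[C@@H]3C(=O)O | target

## Step count and least certain steps

Total step count: 30. Longest linear sequence: 30 steps (1 or 2 to 41; ester 21 enters as a purchased reagent in step 16).

**Step 18 (key step).** The rearrangement may be slow because the boat presses the C19 silyloxy group against the C11 methylene. The ketene acetal could then revert to lactone by adventitious hydrolysis, or be diverted by C-silylation, before it rearranges. Fallback, an ionic closure in place of the pericyclic one: hydroxy ester 24 is isolated before lactonisation and converted with ClP(O)(OEt)2 and pyridine into the allylic diethyl phosphate F1. KN(SiMe3)2 in THF (−78 to 0 °C) then forms the ester enolate at C4, which displaces phosphate with allylic transposition (intramolecular syn SN2′, six-membered ring) to give the 1(10)-ene methyl ester F2. LiAlH4 reduces F2 to the 19-alcohol, and the route is rejoined at 29. In this variant the C4 configuration rests on a cyclic ionic transition state and would have to be checked.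

**Step 13.** The C12 enol or enolate of the ketone may add to the aldehyde instead (six-membered aldol closure to a bicyclo[2.2.2]octane), or the benzoin adduct may revert, because carbene addition to a hindered ketone is reversible. Fallback, a reductive closure: keto aldehyde 17 is treated with SmI2 in THF at −78 °C (ketyl–aldehyde pinacol coupling, five-membered ring) to give the cis-13,16-diol F3. Its secondary hydroxyl is oxidised with SO3·pyridine, DMSO and Et3N, and the route is rejoined at 18.

**Step 16.** Alkyl transfer may outrun CO insertion and give the direct coupling product, or the B-alkyl group may be lost by protodeboronation under the aqueous base. Fallback, with the C1 carbon brought in first: enol triflate 20 is formylated (Pd(PPh3)4, CO, Bu3SnH) to the enal F4. The diorganozinc F5, bis(4-methoxy-3-methyl-4-oxobutyl)zinc, is made from methyl 4-iodo-2-methylbutanoate and Et2Zn. F5 is added to F4 with Ti(Oi-Pr)4 and the bis(trifluoromethanesulfonamide) of trans-cyclohexane-1,2-diamine, using the antipode that gives the (1S)-carbinol. This gives hydroxy ester 24 directly, which is lactonised as in step 17, and the route is rejoined at 25.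

**Step 21.** Hydrogen abstraction at the tertiary allylic positions C5 or C9 would lead to transposed or over-oxidised products, and conversion may stall on this hindered alkene. Fallback, using the C19 carboxyl to oxygenate ring A: acid 28 is iodolactonised (I2, NaHCO3, MeCN) to the 1β-iodo-19,10-lactone F6, and DBU then eliminates hydrogen iodide to give the 1-ene 19,10-lactone F7. Pd(PPh3)4 transposes the allylic lactone with retention on the α face to the 1(10)-ene 19,2α-lactone F8, which LiAlH4 opens to the 2α,19-diol F9. Selective silylation of the primary hydroxyl (TBSCl, imidazole) rejoins the route at 32.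

**Step 24.** Congestion at C10 under the axial C19 group may slow the [2,3] shift, so the organolithium is instead protonated or undergoes a [1,2] shift. Fallback, a [3,3] shift from the same oxygen: alcohol 32 is esterified with benzyloxyacetic acid (dicyclohexylcarbodiimide, 4-dimethylaminopyridine) to the glycolate F10. Ireland–Claisen rearrangement of its chelated silyl ketene acetal (KN(SiMe3)2, Me3SiCl, THF, −78 °C to rt) delivers the α-benzyloxy acid F11 with the new C10–C20 bond on the α face. Hydrogenation (H2, Pd/C) saturates C1=C2 and removes the benzyl group to give the α-hydroxy acid F12, which Pb(OAc)4 cleaves to the C20 aldehyde F13. NaBH4 reduces F13, and the route is rejoined at 36.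

## Further compounds

F1 | step 18 | allylic diethyl phosphate of (1S)-hydroxy ester 24 | C14(OCCO4)C[C@]23C[C@@]1(O[Si](C)(C)C(C)(C)C)CC[C@H]2C([C@@H](OP(=O)(OCC)OCC)CCC(C)C(=O)OC)=C[C@@H]3CO[Si](C)(C)C(C)(C)C
F2 | step 18 | tetracyclic 1(10)-ene 19-methyl ester | C14(OCCO4)C[C@]23C[C@@]1(O[Si](C)(C)C(C)(C)C)CC[C@H]2C1=CCC[C@@](C)(C(=O)OC)[C@H]1[C@@H]3CO[Si](C)(C)C(C)(C)C
F3 | step 13 | tricyclic cis-13,16-diol with enol triflate (C16 configuration open) | OC1C[C@]23C[C@@]1(O)CC[C@H]2C(OS(=O)(=O)C(F)(F)F)=C[C@@H]3CO[Si](C)(C)C(C)(C)C
F4 | step 16 | tricyclic enal (formyl on C10; C10=C5; C16 ketal; 13-OTBS; 7-OTBS) | C14(OCCO4)C[C@]23C[C@@]1(O[Si](C)(C)C(C)(C)C)CC[C@H]2C(C=O)=C[C@@H]3CO[Si](C)(C)C(C)(C)C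
F5 | step 16 | bis(4-methoxy-3-methyl-4-oxobutyl)zinc | COC(=O)C(C)CC[Zn]CCC(C)C(=O)OC
F6 | step 21 | 1β-iodo-19,10-lactone | C14(OCCO4)C[C@]23C[C@@]1(O[Si](C)(C)C(C)(C)C)CC[C@H]2[C@]15[C@H](I)CC[C@@](C)(C(=O)O5)[C@H]1[C@@H]3CO[Si](C)(C)C(C)(C)C
F7 | step 21 | 1-ene 19,10-lactone | C14(OCCO4)C[C@]23C[C@@]1(O[Si](C)(C)C(C)(C)C)CC[C@H]2[C@]15C=CC[C@@](C)(C(=O)O5)[C@H]1[C@@H]3CO[Si](C)(C)C(C)(C)C
F8 | step 21 | 1(10)-ene 19,2α-lactone | C14(OCCO4)C[C@]23C[C@@]1(O[Si](C)(C)C(C)(C)C)CC[C@H]2C1=C[C@@H]5C[C@@](C)(C(=O)O5)[C@H]1[C@@H]3CO[Si](C)(C)C(C)(C)C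
F9 | step 21 | 1(10)-ene 2α,19-diol | C14(OCCO4)C[C@]23C[C@@]1(O[Si](C)(C)C(C)(C)C)CC[C@H]2C1=C[C@@H](O)C[C@@](C)(CO)[C@H]1[C@@H]3CO[Si](C)(C)C(C)(C)C
F10 | step 24 | 2α-(benzyloxyacetate) of 32 | C14(OCCO4)C[C@]23C[C@@]1(O[Si](C)(C)C(C)(C)C)CC[C@H]2C1=C[C@@H](OC(=O)COCc5ccccc5)C[C@@](C)(CO[Si](C)(C)C(C)(C)C)[C@H]1[C@@H]3CO[Si](C)(C)C(C)(C)C
F11 | step 24 | 1-ene α-benzyloxy acid on C10 (carbinol configuration open) | C14(OCCO4)C[C@]23C[C@@]1(O[Si](C)(C)C(C)(C)C)CC[C@H]2[C@]1(C(OCc5ccccc5)C(=O)O)C=CC[C@@](C)(CO[Si](C)(C)C(C)(C)C)[C@H]1[C@@H]3CO[Si](C)(C)C(C)(C)C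
F12 | step 24 | saturated α-hydroxy acid on C10 (carbinol configuration open) | C14(OCCO4)C[C@]23C[C@@]1(O[Si](C)(C)C(C)(C)C)CC[C@H]2[C@]1(C(O)C(=O)O)CCC[C@@](C)(CO[Si](C)(C)C(C)(C)C)[C@H]1[C@@H]3CO[Si](C)(C)C(C)(C)C
F13 | step 24 | C20 aldehyde with saturated ring A | C14(OCCO4)C[C@]23C[C@@]1(O[Si](C)(C)C(C)(C)C)CC[C@H]2[C@]1(C=O)CCC[C@@](C)(CO[Si](C)(C)C(C)(C)C)[C@H]1[C@@H]3CO[Si](C)(C)C(C)(C)C
A1 | alternative 1 | ring A triester with C10 vinyl group and C6-linked 2-silyloxydiene carrying the propargyl arm | C[Si](C)(C)C#CCC(=CC(O[Si](C)(C)C(C)(C)C)=C)[C@@H](C(=O)OC)[C@@H]1[C@](C)(C(=O)OC)CCC[C@]1(C=C)C(=O)OC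
A2 | alternative 1 | tricyclic A/B/C 13-silyl enol ether with C8 propargyl arm | C[Si](C)(C)C#CC[C@]12C=C(O[Si](C)(C)C(C)(C)C)CC[C@H]1[C@]1(C(=O)OC)CCC[C@@](C)(C(=O)OC)[C@H]1[C@@H]2C(=O)OC
A3 | alternative 2 | ent-kauranoid 6-mesylate 7-ol 19,20-dimethyl ester 13-methoxymethyl ether (C7 configuration open) | C=C1C[C@]23C[C@@]1(OCOC)CC[C@H]2[C@]1(C(=O)OC)CCC[C@@](C)(C(=O)OC)[C@H]1[C@H](OS(C)(=O)=O)C3O
A4 | alternative 2 | gibberellin 7-aldehyde 19,20-dimethyl ester 13-methoxymethyl ether | C=C1C[C@]23C[C@@]1(OCOC)CC[C@H]2[C@]1(C(=O)OC)CCC[C@@](C)(C(=O)OC)[C@H]1[C@@H]3C=O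
A5 | alternative 3 | hydrindane triester with C8-spiro cyclopentane-1,2-dione and C9 acetyl group | O=C1C(=O)CC2(C1)[C@@H](C(C)=O)[C@]1(C(=O)OC)CCC[C@@](C)(C(=O)OC)[C@H]1[C@@H]2C(=O)OC
A6 | alternative 3 | 13-hydroxy-11,16-dioxo-17-nor tetracyclic triester | O=C1C[C@]23C[C@@]1(O)CC(=O)[C@H]2[C@]1(C(=O)OC)CCC[C@@](C)(C(=O)OC)[C@H]1[C@@H]3C(=O)OC
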